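Readings and results are simulated on assumed constants; the scatter is artificial.

Two lengths and one comparison are asked of us, and oak and birch share one charge, so birch is oak stopped earlier.

| flask | J | G | remark | time |
|---|---|---|---|---|
| south-east | 0.090 M | 4.5 mM | run made earlier |  |
| south-west | 0.14 M | 4.5 mM | run made earlier |  |
| oak | 0.18 M | 4.5 mM |  | 8.0 h |
| birch | 0.18 M | 4.5 mM |  | 4.0 h |

| south-east: time / h | south-east: L / % | south-west: time / h | south-west: L / % |
|---|---|---|---|
| 0.833 | 3.2 | 0.833 | 3.9 |
| 1.33 | 5.2 | 1.33 | 4.9 |
| 2.00 | 6.4 | 2.00 | 6.5 |
| 4.00 | 9.7 | 4.00 | 9.5 |
| 6.00 | 13.9 | 6.00 | 13.1 |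
| 10.0 | 16.8 | 10.0 | 21.9 |

(each reading ± 0.5 percentage points)

1. which of the two ends with the longer chains by the average number of monomer units in a chain (chains begun, living or dead) ("neither" if they lie within 10 %) (oak / birch / neither)
2. average number of monomer units in a chain (chains begun, living or dead) at the end, oak
3. average number of monomer units in a chain (chains begun, living or dead) at the end, birch

- the average divides the monomer in chains by the number of chains begun, living and dead together
- the earlier runs do not show the number of chains; that part of a forecast is a guess

We carry the charge ratio, J charged per G charged, 40.0. If each G begins one chain, which is a guess, the units per chain (number-average degree of polymerisation) are this ratio times the fraction of J turned to L.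

Turn the question round: with equal chain numbers, "neither" needs L in oak to stay under 10.6 %, which is the mean reading of the earlier runs at 4.00 h, 9.60 %, taken as our estimate for birch and raised by the margin. The two runs read alike up to 6.00 h, though they part at 10.0 h, so we carry their mean percent to 0.18 M. We replace the bending curve by its mean slope from 4.00 h to 10.0 h, where the mean is 19.4 %, and this gives 16.1 % for oak. At 6.00 h that line falls below the mean reading by 0.65 percentage points, far less than the 5.5 points by which oak clears the limit. Our lengths are 6.44 for oak and 3.84 for birch.

The forecast says oak, with 6.6 for oak and 3.9 for birch, counting “one per G, all begun early”; its oak figure lies a little above ours.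

The flask gives oak, with 7.44 for oak and 4.26 for birch.

    L + D → J + D, rate k1*[D] as long as [L] is above zero (k = 0.00520 min⁻¹)
    J + G → D + L (k = 0.250 M⁻¹ min⁻¹)
    J + D → L + D, rate k3*[D]*[J] (k = 0.120 M⁻¹ min⁻¹)

In oak, L stands at 18.6 % and cD at 0.00450 M, with G at 0 %, so the ratio gives 7.44. A second flask, birch charged instead with 0.45 M of J and read at the same time, has the ratio 100, and with L at 11.5 % its length is 11.5. In birch at 4.00 h, L is made 3.72 times faster than it is used up, each step taken net. At that time L stands in birch at 10.7 % of the J charged.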